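**Retrosynthetic overview**

1. The target ⇐ cross-metathesis of a ring C allyl group with 2-methylbut-3-en-2-ol ⇐ equatorial methyl addition to a ring B ketone (17).
2. Rings A (oxepane) and B (cyclohexane) are closed together, last of all rings, by a silyl triflate-triggered diepoxide oxa-/carbacyclisation terminated by a regiodefined silyl enol ether (15).
3. 15 ⇐ a new nickel-catalysed reductive ring-opening alkenylation joins cyclopropyl ketone 5 (its two ring CH2 groups become the ethylene bridge) to ring C alkenyl triflate 14.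
4. 5 ⇐ cyclopropyl methyl ketone + geranyl bromide, then Shi epoxidation (organocatalytic; first stereocentres, and the source of all five stereocentres of rings A and B).
5. 14 (ring C, a ring from the start) ⇐ 2-methylcyclohexane-1,3-dione by allylation, oxazaborolidine-catalysed desymmetrising reduction, methylation and enol triflation.

Assumption: ring A = oxepane, ring B = its fused cyclohexane, ring C = the cyclohexene; the bicycle carries 1-benzoxepine locants (O1, C2 … C5a, C6 … C9a); the D-fructose-derived Shi ketone is taken to give R-configured epoxides from E-trisubstituted alkenes, as it does with trans-β-methylstyrene.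

**Route**

Step 1
Reactants: 1 cyclopropyl methyl ketone; 2 geranyl bromide [(2E)-1-bromo-3,7-dimethylocta-2,6-diene]
Product: 4 (4E)-1-cyclopropyl-5,9-dimethyldeca-4,8-dien-1-one, via lithium enolate 3 (not isolated)
Conditions: 1 (1.5 equiv), LiN(iPr)2, THF, −78 °C; then 2, DMPU, −78 → 0 °C
Reagents that add atoms: none
Why: Kinetic deprotonation can only occur at the methyl group (an enolate exocyclic to the cyclopropane is too strained), and the lithium enolate displaces the primary allylic bromide (enolate C-alkylation, SN2) without touching the E double bond.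

Step 2
Reactants: 4 (4E)-1-cyclopropyl-5,9-dimethyldeca-4,8-dien-1-one
Product: 5 (4R,5R,8R)-1-cyclopropyl-4,5:8,9-diepoxy-5,9-dimethyldecan-1-one
Conditions: D-fructose-derived Shi ketone (2 × 30 mol %), Oxone (2KHSO5·KHSO4·K2SO4), K2CO3, Bu4NHSO4, Na2B4O7/Na2EDTA buffer (pH 10.5), MeCN–CH2(OMe)2–H2O, 0 °C
Reagents that add atoms: potassium peroxymonosulfate KHSO5 (from Oxone), [K+].[O-]S(=O)(=O)OO
Why: Shi asymmetric epoxidation: the chiral dioxirane transfers oxygen to both electron-rich trisubstituted alkenes through the spiro transition state, which sets C4, C5 and C8 as R (the first stereocentres, set by the organocatalyst), while the ketone and the cyclopropane are inert at this pH.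

Step 3
Reactants: 6 2-methylcyclohexane-1,3-dione; 7 allyl bromide
Product: 8 2-methyl-2-(prop-2-en-1-yl)cyclohexane-1,3-dione
Conditions: 7, aq NaOH (1 M), Bu4NI (cat.), rt
Reagents that add atoms: none
Why: C-Alkylation of the stabilised 1,3-diketone enolate by the allylic bromide (enolate alkylation) gives the quaternary but still achiral dione whose two carbonyl groups are enantiotopic.

Step 4
Reactants: 8 2-methyl-2-(prop-2-en-1-yl)cyclohexane-1,3-dione
Product: 9 (2R,3R)-3-hydroxy-2-methyl-2-(prop-2-en-1-yl)cyclohexan-1-one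
Conditions: (S)-2-methyl-CBS-oxazaborolidine (20 mol %), catecholborane (1.1 equiv), toluene, −78 → −40 °C; MeOH, then aq NaOH wash
Reagents that add atoms: none
Why: Corey–Bakshi–Shibata reduction used as an enantiotopic-group-selective desymmetrisation: the (S)-oxazaborolidine delivers hydride to the carbonyl face that gives the R carbinol (quaternary carbon as the large group), and only the carbonyl for which this face is also anti to the pseudo-axial allyl group reacts fast, so the hydroxyl ends up cis to allyl and the quaternary centre is fixed as R.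

Step 5
Reactants: 9 (2R,3R)-3-hydroxy-2-methyl-2-(prop-2-en-1-yl)cyclohexan-1-one
Product: 10 (2R,3R)-2-methyl-2-(prop-2-en-1-yl)-3-(triethylsilyloxy)cyclohexan-1-one
Conditions: Et3SiCl, imidazole, CH2Cl2, 0 °C → rt
Reagents that add atoms: chlorotriethylsilane, CC[Si](Cl)(CC)CC
Why: O-Silylation under mild base protects the ketol against retro-aldol opening and masks the hydroxyl for the enolate, nickel and Lewis acid steps, with no change at either stereocentre.

Step 6
Reactants: 10 (2R,3R)-2-methyl-2-(prop-2-en-1-yl)-3-(triethylsilyloxy)cyclohexan-1-one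
Product: 12 (2R,3R,6RS)-2,6-dimethyl-2-(prop-2-en-1-yl)-3-(triethylsilyloxy)cyclohexan-1-one, via lithium enolate 11 (not isolated)
Conditions: LiN(iPr)2, THF, −78 °C; then MeI, −78 → −20 °C
Reagents that add atoms: iodomethane, CI
Why: Enolate alkylation at the only enolisable α-carbon (the other is quaternary); the new methyl-bearing centre forms as a mixture, which does not matter because it becomes sp2 in step 7.

Step 7
Reactants: 12 (2R,3R,6RS)-2,6-dimethyl-2-(prop-2-en-1-yl)-3-(triethylsilyloxy)cyclohexan-1-one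
Product: 14 (5R,6R)-2,6-dimethyl-6-(prop-2-en-1-yl)-5-(triethylsilyloxy)cyclohex-1-en-1-yl trifluoromethanesulfonate, via potassium enolate 13 (not isolated)
Conditions: KN(SiMe3)2, THF, −78 → 0 °C; then PhNTf2, −78 °C → rt
Reagents that add atoms: N-phenylbis(trifluoromethanesulfonyl)imide, O=S(=O)(N(c1ccccc1)S(=O)(=O)C(F)(F)F)C(F)(F)F
Why: Enol triflate formation: only one enolate regioisomer exists, and its O-sulfonylation gives the tetrasubstituted alkenyl triflate that already holds the ring C double bond in its final place.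

Step 8
Reactants: 5 (4R,5R,8R)-1-cyclopropyl-4,5:8,9-diepoxy-5,9-dimethyldecan-1-one; 14 (5R,6R)-2,6-dimethyl-6-(prop-2-en-1-yl)-5-(triethylsilyloxy)cyclohex-1-en-1-yl trifluoromethanesulfonate
Product: 15 (3Z,7R,8R,11R)-7,8:11,12-diepoxy-1-[(5R,6S)-2,6-dimethyl-6-(prop-2-en-1-yl)-5-(triethylsilyloxy)cyclohex-1-en-1-yl]-8,12-dimethyl-4-(triethylsilyloxy)tridec-3-ene
Conditions: 5 (1.5 equiv), 14 (1.0 equiv), NiCl2(dme) (10 mol %), 2,2':6',2''-terpyridine (10 mol %), Et3SiCl (2 equiv), Mn powder (3 equiv), 2,6-lutidine (0.5 equiv), DMA–THF, 0 °C → rt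
Reagents that add atoms: chlorotriethylsilane, CC[Si](Cl)(CC)CC
Why: Proposed new method: nickel-catalysed reductive ring-opening alkenylation of a non-aryl cyclopropyl ketone with an alkenyl triflate and a chlorosilane; low-valent (terpyridine)nickel made by Mn inserts into the carbonyl-activated proximal C–C bond of the cyclopropane while Et3SiCl silylates oxygen, giving through a cisoid six-membered oxanickelacycle a γ-nickelated Z silyl enol ether (the one-carbon homologue of the siloxyallylnickel species formed from enones), which after reduction takes up triflate 14 by oxidative addition and forms the C(sp3)–C(sp2) bond by reductive elimination, so that the two cyclopropane CH2 groups become the ethylene bridge between the halves and the enol ether is fixed on the side that must later close ring B; no stereocentre is formed, and the epoxides should survive because no iodide or strong Lewis acid is present; the closest known reaction types are the nickel-catalysed reductive conjugate addition of organic halides to enones with chlorosilanes (silyl enol ether products) and nickel–terpyridine ring-opening cross-couplings of cyclopropyl ketones with organozinc reagents or alkyl halides.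

Step 9
Reactants: 15 (3Z,7R,8R,11R)-7,8:11,12-diepoxy-1-[(5R,6S)-2,6-dimethyl-6-(prop-2-en-1-yl)-5-(triethylsilyloxy)cyclohex-1-en-1-yl]-8,12-dimethyl-4-(triethylsilyloxy)tridec-3-ene
Product: 17 (3R,5aR,6R,9aR)-3-hydroxy-6-{2-[(5R,6S)-5-hydroxy-2,6-dimethyl-6-(prop-2-en-1-yl)cyclohex-1-en-1-yl]ethyl}-2,2,5a-trimethylperhydro-1-benzoxepin-7-one, via silylated bicyclic ketone 16 (not isolated)
Conditions: TMSOTf (1.2 equiv), 2,6-di-tert-butyl-4-methylpyridine, CH2Cl2, −78 °C, 30 min; Et3N, evaporate; then Bu4NF, THF, 0 °C → rt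
Reagents that add atoms: none
Why: Biomimetic tandem oxa-/carbacyclisation of a 1,5-diepoxide terminated by a silyl enol ether: the silylated terminal epoxide is opened at its tertiary carbon by the oxygen of the internal epoxide (ring A, C3 keeps its R configuration), the Z enol ether then attacks the tertiary carbon of the bridged epoxonium ion with inversion through a chair (ring B, trans fusion, C5a and C9a fixed by the internal epoxide, side chain equatorial at C6), and fluoride removes all silyl groups while equilibrating C6 to the equatorial epimer.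

Step 10
Reactants: 17 (3R,5aR,6R,9aR)-3-hydroxy-6-{2-[(5R,6S)-5-hydroxy-2,6-dimethyl-6-(prop-2-en-1-yl)cyclohex-1-en-1-yl]ethyl}-2,2,5a-trimethylperhydro-1-benzoxepin-7-one
Product: 18 (3R,5aR,6R,7S,9aR)-6-{2-[(5R,6S)-5-hydroxy-2,6-dimethyl-6-(prop-2-en-1-yl)cyclohex-1-en-1-yl]ethyl}-2,2,5a,7-tetramethylperhydro-1-benzoxepine-3,7-diol
Conditions: MeLi/CeCl3 (6 equiv each, premixed in THF, −78 °C), then 17, −78 → −40 °C; aq NH4Cl
Reagents that add atoms: methyllithium, C[Li]
Why: 1,2-Addition of the weakly basic organocerium reagent MeCeCl2 (no enolisation): axial approach to the ring B ketone is blocked by the axial C5a methyl group (1,3-diaxial), so methyl enters equatorially and the new hydroxyl is axial, which is the 7S configuration of the target.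

Step 11
Reactants: 18 (3R,5aR,6R,7S,9aR)-6-{2-[(5R,6S)-5-hydroxy-2,6-dimethyl-6-(prop-2-en-1-yl)cyclohex-1-en-1-yl]ethyl}-2,2,5a,7-tetramethylperhydro-1-benzoxepine-3,7-diol; 19 2-methylbut-3-en-2-ol
Product: 20 (3R,5aR,6R,7S,9aR)-6-{2-[(5R,6S)-5-hydroxy-6-[(2E)-4-hydroxy-4-methylpent-2-en-1-yl]-2,6-dimethylcyclohex-1-en-1-yl]ethyl}-2,2,5a,7-tetramethylperhydro-1-benzoxepine-3,7-diol
Conditions: 19 (10 equiv), [RuCl2(H2IMes)(=CH–C6H4-2-OiPr)] (second-generation Hoveyda–Grubbs catalyst, 5 mol %), CH2Cl2, 40 °C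
Reagents that add atoms: none
Why: Olefin cross-metathesis of the only terminal alkene with a bulky tertiary allylic alcohol gives the E-disubstituted alkene under thermodynamic control, while the tetrasubstituted ring C alkene and the free hydroxyls do not react.

**Compound list**

1 | cyclopropyl methyl ketone | CC(=O)C1CC1 | starting material
2 | geranyl bromide, (2E)-1-bromo-3,7-dimethylocta-2,6-diene | CC(C)=CCC/C(C)=C/CBr | starting material
3 | lithium 1-cyclopropylethen-1-olate (not isolated) | C=C(O[Li])C1CC1 | intermediate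
4 | (4E)-1-cyclopropyl-5,9-dimethyldeca-4,8-dien-1-one | CC(C)=CCC/C(C)=C/CCC(=O)C1CC1 | intermediate
5 | (4R,5R,8R)-1-cyclopropyl-4,5:8,9-diepoxy-5,9-dimethyldecan-1-one | O=C(C1CC1)CC[C@H]2O[C@]2(C)CC[C@H]3OC3(C)C | intermediate
6 | 2-methylcyclohexane-1,3-dione | CC1C(=O)CCCC1=O | starting material
7 | allyl bromide | C=CCBr | starting material
8 | 2-methyl-2-(prop-2-en-1-yl)cyclohexane-1,3-dione | C=CCC1(C)C(=O)CCCC1=O | intermediate
9 | (2R,3R)-3-hydroxy-2-methyl-2-(prop-2-en-1-yl)cyclohexan-1-one | O=C1[C@](C)(CC=C)[C@H](O)CCC1 | intermediate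
10 | (2R,3R)-2-methyl-2-(prop-2-en-1-yl)-3-(triethylsilyloxy)cyclohexan-1-one | O=C1[C@](C)(CC=C)[C@H](O[Si](CC)(CC)CC)CCC1 | intermediate
11 | lithium (5R,6R)-6-methyl-6-(prop-2-en-1-yl)-5-(triethylsilyloxy)cyclohex-1-en-1-olate (not isolated) | [Li]OC1=CCC[C@@H](O[Si](CC)(CC)CC)[C@@]1(C)CC=C | intermediate
12 | (2R,3R,6RS)-2,6-dimethyl-2-(prop-2-en-1-yl)-3-(triethylsilyloxy)cyclohexan-1-one | O=C1C(C)CC[C@@H](O[Si](CC)(CC)CC)[C@@]1(C)CC=C | intermediate
13 | potassium (5R,6R)-2,6-dimethyl-6-(prop-2-en-1-yl)-5-(triethylsilyloxy)cyclohex-1-en-1-olate (not isolated) | [K]OC1=C(C)CC[C@@H](O[Si](CC)(CC)CC)[C@@]1(C)CC=C | intermediate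
14 | (5R,6R)-2,6-dimethyl-6-(prop-2-en-1-yl)-5-(triethylsilyloxy)cyclohex-1-en-1-yl trifluoromethanesulfonate | O=S(=O)(OC1=C(C)CC[C@@H](O[Si](CC)(CC)CC)[C@@]1(C)CC=C)C(F)(F)F | intermediate
15 | (3Z,7R,8R,11R)-7,8:11,12-diepoxy-1-[(5R,6S)-2,6-dimethyl-6-(prop-2-en-1-yl)-5-(triethylsilyloxy)cyclohex-1-en-1-yl]-8,12-dimethyl-4-(triethylsilyloxy)tridec-3-ene | CC[Si](CC)(CC)O/C(CC[C@H]1O[C@]1(C)CC[C@H]2OC2(C)C)=C\CCC3=C(C)CC[C@@H](O[Si](CC)(CC)CC)[C@@]3(C)CC=C | intermediate
16 | (3R,5aR,6R,9aR)-6-{2-[(5R,6S)-2,6-dimethyl-6-(prop-2-en-1-yl)-5-(triethylsilyloxy)cyclohex-1-en-1-yl]ethyl}-2,2,5a-trimethyl-3-(trimethylsilyloxy)perhydro-1-benzoxepin-7-one (not isolated) | CC1=C(CC[C@@H]2[C@@]3(C)CC[C@@H](O[Si](C)(C)C)C(C)(C)O[C@@H]3CCC2=O)[C@](C)(CC=C)[C@H](O[Si](CC)(CC)CC)CC1 | intermediate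
17 | (3R,5aR,6R,9aR)-3-hydroxy-6-{2-[(5R,6S)-5-hydroxy-2,6-dimethyl-6-(prop-2-en-1-yl)cyclohex-1-en-1-yl]ethyl}-2,2,5a-trimethylperhydro-1-benzoxepin-7-one | CC1=C(CC[C@@H]2[C@@]3(C)CC[C@@H](O)C(C)(C)O[C@@H]3CCC2=O)[C@](C)(CC=C)[C@H](O)CC1 | intermediate
18 | (3R,5aR,6R,7S,9aR)-6-{2-[(5R,6S)-5-hydroxy-2,6-dimethyl-6-(prop-2-en-1-yl)cyclohex-1-en-1-yl]ethyl}-2,2,5a,7-tetramethylperhydro-1-benzoxepine-3,7-diol | CC1=C(CC[C@@H]2[C@@]3(C)CC[C@@H](O)C(C)(C)O[C@@H]3CC[C@]2(C)O)[C@](C)(CC=C)[C@H](O)CC1 | intermediate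
19 | 2-methylbut-3-en-2-ol | C=CC(C)(C)O | starting material
20 | (3R,5aR,6R,7S,9aR)-6-{2-[(5R,6S)-5-hydroxy-6-[(2E)-4-hydroxy-4-methylpent-2-en-1-yl]-2,6-dimethylcyclohex-1-en-1-yl]ethyl}-2,2,5a,7-tetramethylperhydro-1-benzoxepine-3,7-diol | CC1=C(CC[C@@H]2[C@@]3(C)CC[C@@H](O)C(C)(C)O[C@@H]3CC[C@]2(C)O)[C@](C)(C/C=C/C(C)(C)O)[C@H](O)CC1 | target

**Step count and risks**

Total step count: 11. Longest linear sequence: 9 steps (6 → 20, steps 3 to 11); the other branch is 6 steps (1 → 20, steps 1, 2, 8 to 11).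

Steps most likely to fail:

Step 8 (the proposed new reaction). Dialkyl-type cyclopropyl ketones are harder to activate than aryl ones, the alkenyl triflate is tetrasubstituted, and the chlorosilane or the manganese salts may open the trisubstituted epoxides. The fallback uses known chemistry only, sets out from 2 and 14, and comes back at 15. Geranyl bromide 2 alkylates the dianion of dimethyl (2-oxopropyl)phosphonate (NaH, then n-BuLi, THF, 0 °C) at the terminal carbon to give dimethyl [(5E)-6,10-dimethyl-2-oxoundeca-5,9-dien-1-yl]phosphonate F1. Shi epoxidation as in step 2 gives dimethyl [(5R,6R,9R)-5,6:9,10-diepoxy-6,10-dimethyl-2-oxoundecyl]phosphonate F2. Triflate 14 is coupled with BrZnCH2CO2Et (Pd(PPh3)4, THF, 60 °C) to ethyl 2-[(5R,6S)-2,6-dimethyl-6-(prop-2-en-1-yl)-5-(triethylsilyloxy)cyclohex-1-en-1-yl]acetate F3, which iBu2AlH (CH2Cl2, −78 °C) reduces to 2-[(5R,6S)-2,6-dimethyl-6-(prop-2-en-1-yl)-5-(triethylsilyloxy)cyclohex-1-en-1-yl]acetaldehyde F4. Horner–Wadsworth–Emmons reaction of F2 with F4 (LiCl, iPr2NEt, MeCN) gives (2E,7R,8R,11R)-7,8:11,12-diepoxy-1-[(5R,6S)-2,6-dimethyl-6-(prop-2-en-1-yl)-5-(triethylsilyloxy)cyclohex-1-en-1-yl]-8,12-dimethyltridec-2-en-4-one F5. Its 1,4-hydrosilylation (RhCl(PPh3)3, Et3SiH, toluene, 50 °C) places the enol ether regiospecifically and gives 15.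

Step 9. The cascade normally gives moderate yields, and here the electron-rich tetrasubstituted ring C alkene could trap the silylated oxocarbenium ion (Prins-type) before it loses silicon. The fallback cyclises before ring C is attached; it sets out from 2 and 14, by way of the ketophosphonate diepoxide F2 and the aldehyde F4 made as in the fallback to step 8, and comes back at 17. F2 is converted (LiN(SiMe3)2, Me3SiCl, THF, −78 °C) into dimethyl [(5R,6R,9R)-5,6:9,10-diepoxy-6,10-dimethyl-2-(trimethylsilyloxy)undec-1-en-1-yl]phosphonate F6, which is cyclised alone (TMSOTf, 2,6-di-tert-butyl-4-methylpyridine, CH2Cl2, −78 °C; then Bu4NF) to dimethyl [(3R,5aS,9aR)-3-hydroxy-2,2,5a-trimethyl-7-oxoperhydro-1-benzoxepin-6-yl]phosphonate F7. Horner–Wadsworth–Emmons reaction of F7 with F4 (Ba(OH)2, THF–H2O) gives (3R,5aR,9aR)-3-hydroxy-6-{2-[(5R,6S)-2,6-dimethyl-6-(prop-2-en-1-yl)-5-(triethylsilyloxy)cyclohex-1-en-1-yl]ethylidene}-2,2,5a-trimethylperhydro-1-benzoxepin-7-one F8. Conjugate reduction with [(Ph3P)CuH]6 (toluene, rt) gives (3R,5aR,6R,9aR)-3-hydroxy-6-{2-[(5R,6S)-2,6-dimethyl-6-(prop-2-en-1-yl)-5-(triethylsilyloxy)cyclohex-1-en-1-yl]ethyl}-2,2,5a-trimethylperhydro-1-benzoxepin-7-one F9, and Bu4NF (THF, rt) removes the silyl group and equilibrates C6 to give 17.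

Step 4. The catalyst must choose between two enantiotopic carbonyls and two faces, and the methyl/allyl difference may give only moderate diastereo- and enantioselectivity. The fallback replaces the oxazaborolidine by a biocatalytic desymmetrisation; it sets out from 8 and comes back at 9. An NADPH-dependent ketoreductase selected from a commercial panel for the (2R,3R)-ketol is used with glucose/glucose dehydrogenase cofactor recycling (phosphate buffer pH 7, 30 °C); no new compound is made.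

**Further compounds**

F1 | step 8 | dimethyl [(5E)-6,10-dimethyl-2-oxoundeca-5,9-dien-1-yl]phosphonate | CC(C)=CCC/C(C)=C/CCC(=O)CP(=O)(OC)OC
F2 | step 8 | dimethyl [(5R,6R,9R)-5,6:9,10-diepoxy-6,10-dimethyl-2-oxoundecyl]phosphonate | COP(=O)(OC)CC(=O)CC[C@H]1O[C@]1(C)CC[C@H]2OC2(C)C
F3 | step 8 | ethyl 2-[(5R,6S)-2,6-dimethyl-6-(prop-2-en-1-yl)-5-(triethylsilyloxy)cyclohex-1-en-1-yl]acetate | CCOC(=O)CC1=C(C)CC[C@@H](O[Si](CC)(CC)CC)[C@@]1(C)CC=C
F4 | step 8 | 2-[(5R,6S)-2,6-dimethyl-6-(prop-2-en-1-yl)-5-(triethylsilyloxy)cyclohex-1-en-1-yl]acetaldehyde | O=CCC1=C(C)CC[C@@H](O[Si](CC)(CC)CC)[C@@]1(C)CC=C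
F5 | step 8 | (2E,7R,8R,11R)-7,8:11,12-diepoxy-1-[(5R,6S)-2,6-dimethyl-6-(prop-2-en-1-yl)-5-(triethylsilyloxy)cyclohex-1-en-1-yl]-8,12-dimethyltridec-2-en-4-one | O=C(/C=C/CC1=C(C)CC[C@@H](O[Si](CC)(CC)CC)[C@@]1(C)CC=C)CC[C@H]2O[C@]2(C)CC[C@H]3OC3(C)C
F6 | step 9 | dimethyl [(5R,6R,9R)-5,6:9,10-diepoxy-6,10-dimethyl-2-(trimethylsilyloxy)undec-1-en-1-yl]phosphonate | COP(=O)(OC)C=C(O[Si](C)(C)C)CC[C@H]1O[C@]1(C)CC[C@H]2OC2(C)C
F7 | step 9 | dimethyl [(3R,5aS,9aR)-3-hydroxy-2,2,5a-trimethyl-7-oxoperhydro-1-benzoxepin-6-yl]phosphonate | COP(=O)(OC)C2[C@@]3(C)CC[C@@H](O)C(C)(C)O[C@@H]3CCC2=O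
F8 | step 9 | (3R,5aR,9aR)-3-hydroxy-6-{2-[(5R,6S)-2,6-dimethyl-6-(prop-2-en-1-yl)-5-(triethylsilyloxy)cyclohex-1-en-1-yl]ethylidene}-2,2,5a-trimethylperhydro-1-benzoxepin-7-one | CC1=C(CC=C2[C@@]3(C)CC[C@@H](O)C(C)(C)O[C@@H]3CCC2=O)[C@](C)(CC=C)[C@H](O[Si](CC)(CC)CC)CC1
F9 | step 9 | (3R,5aR,6R,9aR)-3-hydroxy-6-{2-[(5R,6S)-2,6-dimethyl-6-(prop-2-en-1-yl)-5-(triethylsilyloxy)cyclohex-1-en-1-yl]ethyl}-2,2,5a-trimethylperhydro-1-benzoxepin-7-one | CC1=C(CC[C@@H]2[C@@]3(C)CC[C@@H](O)C(C)(C)O[C@@H]3CCC2=O)[C@](C)(CC=C)[C@H](O[Si](CC)(CC)CC)CC1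
F0 | step 4 | none | none
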